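The runs stem from a simulated flask for an exercise, and the scatter is random.

The amounts of target in the blue run climb and then fall, and that fall is what I carry to the set-ups below.

| setting | blue | grey | violet | red | alder | ash | maple | larch |
|---|---|---|---|---|---|---|---|---|
| substrate | 0.25 M | 0.12 M | 0.50 M | 0.25 M | 0.25 M | 0.25 M | 0.25 M (fed, over 7.50 h) | 0.25 M |
| reagent | 0.263 M | 0.263 M | 0.263 M | 0.13 M | 0.263 M | 0.263 M (fed, over 7.50 h) | 0.263 M | 0.263 M |
| remark | run made earlier | run made earlier | run made earlier | run made earlier | one stirred flow tank at steady state, fed with the mixture as stated, mean residence time 15 h | a stirred flask in which reagent is dosed at a steady rate over 7.50 h without added volume, worked up at 15 h | a stirred flask in which substrate is dosed at a steady rate over 7.50 h without added volume, worked up at 15 h | everything together in a closed stirred flask, run for 15 h |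
| time |  |  |  |  |  | 15 h | 15 h | 15 h |

| run | time / h | target / % |
|---|---|---|
| blue | 4.00 | 80 |
| blue | 8.00 | 86 |
| blue | 12.0 | 82 |
| blue | 15.0 | 77 |
| grey | 3.00 | 91 |
| grey | 6.00 | 88 |
| grey | 10.0 | 83 |
| grey | 12.0 | 82 |
| violet | 3.00 | 46 |
| violet | 6.00 | 48 |
| violet | 10.0 | 46 |
| violet | 12.0 | 43 |
| red | 1.50 | 32 |
| red | 4.00 | 48 |
| red | 8.00 | 47 |
| red | 12.0 | 44 |

(scatter of a reading: 1.5 percentage points)

- the stated concentrations are those of everything mixed, before any reaction; amounts are the same in each set-up
- the feed brings no volume worth counting
- the earlier runs were made in a closed, stirred flask

- the set-up with the highest amount of target at the outlet or at the end, in percent of the substrate put in ("none" if the first two lie within 2 percentage points) (alder / ash / maple / larch / none)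
- amount of target at the outlet or at the end, in percent of the substrate put in, alder
- amount of target at the outlet or at the end, in percent of the substrate put in, ash
- amount of target at the outlet or at the end, in percent of the substrate put in, maple
- amount of target at the outlet or at the end, in percent of the substrate put in, larch

I read the blue run as a rate, in fractions of the charge per hour. Up to 4.00 h target climbs at 0.200 h⁻¹. Target already reads 80.0 % of the charge by then, and the next interval climbs at 0.0150 h⁻¹, which these readings put slower by a factor of 13.3. Between the last two readings the rate has turned, and target falls at 0.0167 h⁻¹. The early climb is faster than this fall, so I reckon the late hours by the fall.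

I therefore use the fade constant, the share of standing target lost per hour of its age 0.0158 h⁻¹, read in the blue run from its highest reading to its last. Target of one age survives as its exponential. I replace each flask's ages by their mean and check the error.

If target forms as the dose arrives, ash and maple have a mean age of 11.2 h, and the survival is 0.837. Averaging over the spread of ages such a dose has gives 0.838, so the mean serves there. In alder the mean age gives 0.789, but the tank's spread gives 0.808, so the mean fails by about 2 points. Larch repeats the blue mixture, which read 77 % at 15.0 h. In this reckoning ash and maple share one survival.

The forecast gives alder 65 %, ash 80.5 %, maple 81 %, larch 79.5 % and best none: “With no selectivity gain from dosing, the top three lie within 2 points”.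

The flask gives alder 68.9 %, ash 76.8 %, maple 82.3 % and larch 77.1 %, so the best is maple, 5.2 percentage points above larch.

    substrate + reagent → target, rate k1*[substrate]^0.5*[reagent]^0.5 (k = 0.00680 min⁻¹)
    target ⇌ isomer of the product (K = 10.0, k = 2.90 × 10⁻⁴ min⁻¹)
    substrate ⇌ dormant form (K = 5.50, k = 3.20 × 10⁻⁴ min⁻¹)

Ash ends with 15.0 % isomer of the product, so target plus isomer there comes to 91.8 % of the charge. Undoing the fade over the mean age, I reckon ash back to 91.7 % and maple back to 98.2 %.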